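Ring B of the target carries its oxygen at C6, between C5 and C7, and C10 and C8 are 1,3-related through C9 (labdane numbering). Ring B is therefore cut into a ketone C5–C6–C7, nucleophilic at both α-carbons, and an enoate C10=C9–C8, electrophilic at its β-carbon and acyl carbon. Since C5–C10 also closes ring A, the precursor is an open-chain keto enoate whose only stereocentre is the C4 quaternary carbon. One base treatment zips it up: Michael addition C5→C10 closes ring A, Dieckmann acylation C7→C8 closes ring B, giving the trans-decalin-6,8-dione from which side chain, C6 acetate and C8 methylene follow.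

Key step: step 7

Assumption: ring positions are named by labdane numbering throughout (C4 bears CH3 and CO2CH3, C5 and C10 are the ring-fusion carbons, C6 to C9 complete ring B, C17 is the exocyclic methylene carbon, C19 the ester carbon), and 1, 2, 14 and the (S)-t-BuPHOX ligand are taken as purchasable.

Step 1
Reactants: 1 2,6-dimethylcyclohexanone; 2 allyl chloroformate
Product: 3 2,6-dimethylcyclohex-1-en-1-yl prop-2-en-1-yl carbonate
Conditions: KN(SiMe3)2, THF, −78 °C; then 2, −78 → 0 °C
Reagents that add atoms: none
Why: Enol carbonate formation by O-acylation of the tetrasubstituted potassium enolate; both α-carbons of 1 are equivalent, so only one enolate can form.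

Step 2
Reactants: 3 2,6-dimethylcyclohex-1-en-1-yl prop-2-en-1-yl carbonate
Product: 4 (2S)-2,6-dimethyl-2-(prop-2-en-1-yl)cyclohexan-1-one
Conditions: Pd2(dba)3 (2.5 mol %), (S)-t-BuPHOX (6 mol %), THF, 25 °C
Reagents that add atoms: none
Why: Tsuji decarboxylative asymmetric allylic alkylation: loss of CO2 gives a π-allyl palladium enolate whose C-allylation is steered by the (S)-t-BuPHOX ligand to the 2S quaternary centre, as with the 2-methylcyclohexanone parent, and the C6 epimers do not matter because C6 becomes a carbonyl carbon in step 3.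

Step 3
Reactants: 4 (2S)-2,6-dimethyl-2-(prop-2-en-1-yl)cyclohexan-1-one
Product: 5 (2S)-2-methyl-6-oxo-2-(prop-2-en-1-yl)heptanoic acid
Conditions: Cu(NO3)2·3H2O (5 mol %), O2 (1 atm), AcOH/H2O (9:1), 60 °C
Reagents that add atoms: dioxygen, O=O
Why: Copper-catalysed aerobic oxidative C–C cleavage of an α-substituted cycloalkanone: C6 is the only enolisable position, its α-hydroperoxide fragments to the methyl ketone and the carboxylic acid, and the quaternary stereocentre is not touched.

Step 4
Reactants: 5 (2S)-2-methyl-6-oxo-2-(prop-2-en-1-yl)heptanoic acid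
Product: 6 methyl (2S)-2-methyl-6-oxo-2-(prop-2-en-1-yl)heptanoate
Conditions: MeI, K2CO3, DMF, 23 °C
Reagents that add atoms: iodomethane, CI
Why: Esterification by SN2 O-methylation of the potassium carboxylate; K2CO3 does not enolise the ketone enough for C-methylation.

Step 5
Reactants: 6 methyl (2S)-2-methyl-6-oxo-2-(prop-2-en-1-yl)heptanoate
Product: 7 dimethyl (2E,7S)-3,7-dimethyl-7-(prop-2-en-1-yl)oct-2-enedioate
Conditions: (MeO)2P(O)CH2CO2Me, NaH, THF, 0 → 65 °C; E isomer purified by chromatography
Reagents that add atoms: trimethyl phosphonoacetate, COC(=O)CP(=O)(OC)OC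
Why: Horner–Wadsworth–Emmons olefination of the only ketone in 6 should give mainly the E enoate, and the ester on the quaternary carbon has no α-hydrogen and is inert.

Step 6
Reactants: 7 dimethyl (2E,7S)-3,7-dimethyl-7-(prop-2-en-1-yl)oct-2-enedioate
Product: 8 dimethyl (2E,7S)-3,7-dimethyl-7-(2-oxopropyl)oct-2-enedioate
Conditions: PdCl2 (10 mol %), CuCl (20 mol %), O2 (1 atm), DMF/H2O (7:1), 23 °C
Reagents that add atoms: water, O
Why: Tsuji–Wacker oxidation: Markovnikov oxypalladation of the terminal alkene gives the methyl ketone, while the trisubstituted, electron-poor enoate is not attacked.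

Step 7
Reactants: 8 dimethyl (2E,7S)-3,7-dimethyl-7-(2-oxopropyl)oct-2-enedioate
Product: 10 methyl 6,8-dioxo-11,12,13,14,15,16,17-heptanorlabdan-19-oate, via Michael adduct 9 (not isolated)
Conditions: KOt-Bu (2.2 equiv), t-BuOH/THF (1:5), 0.02 M, 0 → 40 °C; then 1 M HCl
Reagents that add atoms: none
Why: Reversible enolisation lets the C5 enolate add to the enoate β-carbon C10 (Michael addition, 6-exo-trig, closes ring A and creates the C10 quaternary carbon), and after proton transfer the C7 enolate of adduct 9 acylates the C8 ester (Dieckmann condensation, 6-exo-trig, closes ring B) with loss of methoxide; deprotonation of the resulting 1,3-dione makes the sequence irreversible. The closest known reaction type is the consecutive Michael–Claisen annulation of ketones with α,β-unsaturated esters to cyclohexane-1,3-diones, here with the Michael step intramolecular. C10 is set relative to C4 in a chair transition state for ring A in which the developing C9 arm is equatorial, the C10 methyl is axial, and at C4 the ester rather than the methyl takes the axial position syn to it (the smaller group, as in the 1,3-diaxial CO2CH3/CH3 pair of the target). C5 is set with its acyl group equatorial, trans to the C9 arm, and stays epimerisable next to the C6 carbonyl, so the more stable trans ring fusion should result. The selectivity needed is C5 over C7 as Michael donor and C8 over C19 as acyl acceptor: C7 attack on C10 would need an eight-membered ring, and closure of C7 onto the neopentyl C19 ester would give a strained cyclopentane-1,3-dione, whereas six-membered closure onto the unhindered C8 ester is favoured.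

Step 8
Reactants: 10 methyl 6,8-dioxo-11,12,13,14,15,16,17-heptanorlabdan-19-oate
Product: 11 methyl 8-methoxy-6-oxo-11,12,13,14,15,16,17-heptanorlabd-7-en-19-oate
Conditions: MeOH, TsOH·H2O (5 mol %), PhMe, 4 Å molecular sieves, 60 °C
Reagents that add atoms: methanol, CO
Why: Acid-catalysed vinylogous ester formation from the 1,3-dione: methanol should add at the less hindered C8 carbonyl and leave the C6 carbonyl next to the congested C5, as with 4,4-disubstituted cyclohexane-1,3-diones.

Step 9
Reactants: 11 methyl 8-methoxy-6-oxo-11,12,13,14,15,16,17-heptanorlabd-7-en-19-oate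
Product: 13 methyl 8-oxo-11,12,13,14,15,16,17-heptanorlabd-6-en-19-oate, via allylic alcohol 12 (not isolated)
Conditions: NaBH4, CeCl3·7H2O, MeOH, 0 °C; then 1 M HCl, THF, 23 °C
Reagents that add atoms: water, O
Why: Stork–Danheiser transposition: Luche 1,2-reduction of the C6 carbonyl, which spares the hindered methyl ester, then acid hydrolysis of the enol ether with loss of water from C6 gives the 6-en-8-one.

Step 10
Reactants: 14 (2Z)-3-methylpent-2-en-4-yn-1-ol
Product: 15 (2Z)-3-methylpenta-2,4-dien-1-ol
Conditions: H2 (1 atm), Pd/CaCO3 poisoned with Pb(OAc)2 (Lindlar catalyst), quinoline, EtOAc, 0 °C, stopped after one equivalent of H2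
Reagents that add atoms: none
Why: Lindlar semihydrogenation of the terminal alkyne to the vinyl group; the trisubstituted Z alkene is untouched, so the geometry of the later C12=C13 bond is carried in from 14.

Step 11
Reactants: 15 (2Z)-3-methylpenta-2,4-dien-1-ol
Product: 17 (3Z)-5-bromo-3-methylpenta-1,3-diene, via mesylate 16 (not isolated)
Conditions: MsCl, Et3N, THF, −40 °C; then LiBr, −40 → 0 °C; used at once
Reagents that add atoms: lithium bromide, [Li+].[Br-]; methanesulfonyl chloride, CS(=O)(=O)Cl (mesyl group of 16 only)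
Why: Mesylation and SN2 displacement by bromide at low temperature convert the allylic alcohol to the bromide without ionisation, so the Z geometry should be kept.

Step 12
Reactants: 13 methyl 8-oxo-11,12,13,14,15,16,17-heptanorlabd-6-en-19-oate; 17 (3Z)-5-bromo-3-methylpenta-1,3-diene
Product: 19 methyl (12Z)-8-oxo-17-norlabda-6,12,14-trien-19-oate, via C9 epimer 18 (not isolated)
Conditions: LiN(i-Pr)2, THF, −78 °C; 17, DMPU, −78 → −20 °C; then MeOH, NaOMe (0.3 equiv), 23 °C
Reagents that add atoms: none
Why: Kinetic α′-deprotonation of the enone at C9 (its only α′ C–H) and SN2 alkylation by the allylic bromide, which should enter anti to the C10 methyl to give mainly the 9α-alkyl epimer 18; methoxide equilibration through the C8 enolate (reprotonation from the same open α face and the equatorial preference of the side chain) then converts it into the 9β-alkyl, 9α-H isomer 19.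

Step 13
Reactants: 19 methyl (12Z)-8-oxo-17-norlabda-6,12,14-trien-19-oate
Product: 21 methyl (12Z)-6α-hydroxy-8-oxo-17-norlabda-12,14-dien-19-oate, via boryl ketone 20 (not isolated)
Conditions: B2pin2, CuCl (5 mol %), Xantphos (5 mol %), NaOt-Bu (10 mol %), MeOH (2 equiv), THF, 23 °C; then NaBO3·4H2O, THF/H2O, 23 °C
Reagents that add atoms: bis(pinacolato)diboron, CC1(C)OB(OC1(C)C)B1OC(C)(C)C(C)(C)O1; sodium perborate, [Na+].[Na+].O[B-]1(O)OO[B-](O)(O)OO1
Why: Copper-catalysed conjugate borylation of the enone: the copper boryl species adds to C6 from the α face, away from the β-axial C10 methyl and C4 ester, the diene being far less reactive, and perborate oxidation with retention gives the 6α (equatorial) alcohol.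

Step 14
Reactants: 21 methyl (12Z)-6α-hydroxy-8-oxo-17-norlabda-12,14-dien-19-oate
Product: 22 methyl (12Z)-6α-hydroxylabda-8(17),12,14-trien-19-oate
Conditions: Zn, CH2Br2, TiCl4, THF/CH2Cl2, 0 → 23 °C
Reagents that add atoms: dibromomethane, BrCBr
Why: Takai–Lombardo methylenation of the C8 ketone is non-basic, so C9 is not epimerised and the β-hydroxy ketone neither eliminates nor undergoes retro-aldol cleavage, while the ester is inert.

Step 15
Reactants: 22 methyl (12Z)-6α-hydroxylabda-8(17),12,14-trien-19-oate
Product: 23 methyl (12Z)-6α-acetoxylabda-8(17),12,14-trien-19-oate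
Conditions: Ac2O, pyridine, DMAP (10 mol %), CH2Cl2, 23 °C
Reagents that add atoms: acetic anhydride, CC(=O)OC(C)=O
Why: DMAP-catalysed esterification of the secondary 6α alcohol with retention at C6; the homoallylic acetate cannot eliminate towards a carbonyl.

Compound list
1 | 2,6-dimethylcyclohexanone (cis/trans mixture) | CC1CCCC(C)C1=O | starting material
2 | allyl chloroformate | C=CCOC(=O)Cl | starting material
3 | 2,6-dimethylcyclohex-1-en-1-yl prop-2-en-1-yl carbonate (racemic) | C=CCOC(=O)OC1=C(C)CCCC1C | intermediate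
4 | (2S)-2,6-dimethyl-2-(prop-2-en-1-yl)cyclohexan-1-one (both C6 epimers) | C=CC[C@]1(C)CCCC(C)C1=O | intermediate
5 | (2S)-2-methyl-6-oxo-2-(prop-2-en-1-yl)heptanoic acid | CC(=O)CCC[C@@](C)(CC=C)C(=O)O | intermediate
6 | methyl (2S)-2-methyl-6-oxo-2-(prop-2-en-1-yl)heptanoate | CC(=O)CCC[C@@](C)(CC=C)C(=O)OC | intermediate
7 | dimethyl (2E,7S)-3,7-dimethyl-7-(prop-2-en-1-yl)oct-2-enedioate | COC(=O)/C=C(\C)CCC[C@@](C)(CC=C)C(=O)OC | intermediate
8 | dimethyl (2E,7S)-3,7-dimethyl-7-(2-oxopropyl)oct-2-enedioate | COC(=O)/C=C(\C)CCC[C@@](C)(CC(C)=O)C(=O)OC | intermediate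
9 | Michael adduct: methyl 2-acetyl-3-(2-methoxy-2-oxoethyl)-1,3-dimethylcyclohexane-1-carboxylate, ring A only (4β-CO2CH3, 4α-CH3, 5α-H with equatorial acetyl, 10β-CH3) | COC(=O)C[C@@]1(C)CCC[C@](C)(C(=O)OC)[C@@H]1C(C)=O | intermediate
10 | methyl 6,8-dioxo-11,12,13,14,15,16,17-heptanorlabdan-19-oate (trans-fused; 4α-CH3, 5α-H, 10β-CH3; largely enolised) | C1C(=O)CC(=O)[C@@H]2[C@]1(C)CCC[C@]2(C)C(=O)OC | intermediate
11 | methyl 8-methoxy-6-oxo-11,12,13,14,15,16,17-heptanorlabd-7-en-19-oate | C1C(OC)=CC(=O)[C@@H]2[C@]1(C)CCC[C@]2(C)C(=O)OC | intermediate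
12 | methyl 6β-hydroxy-8-methoxy-11,12,13,14,15,16,17-heptanorlabd-7-en-19-oate | C1C(OC)=C[C@@H](O)[C@@H]2[C@]1(C)CCC[C@]2(C)C(=O)OC | intermediate
13 | methyl 8-oxo-11,12,13,14,15,16,17-heptanorlabd-6-en-19-oate | C1C(=O)C=C[C@@H]2[C@]1(C)CCC[C@]2(C)C(=O)OC | intermediate
14 | (2Z)-3-methylpent-2-en-4-yn-1-ol | C#C/C(C)=C\CO | starting material
15 | (2Z)-3-methylpenta-2,4-dien-1-ol | C=C/C(C)=C\CO | intermediate
16 | (2Z)-3-methylpenta-2,4-dien-1-yl methanesulfonate | C=C/C(C)=C\COS(C)(=O)=O | intermediate
17 | (3Z)-5-bromo-3-methylpenta-1,3-diene | C=C/C(C)=C\CBr | intermediate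
18 | methyl (12Z)-8-oxo-17-nor-9-epi-labda-6,12,14-trien-19-oate (9α side chain, 9β-H) | C=C/C(C)=C\C[C@@H]1C(=O)C=C[C@@H]2[C@]1(C)CCC[C@]2(C)C(=O)OC | intermediate
19 | methyl (12Z)-8-oxo-17-norlabda-6,12,14-trien-19-oate (9β side chain, 9α-H) | C=C/C(C)=C\C[C@H]1C(=O)C=C[C@@H]2[C@]1(C)CCC[C@]2(C)C(=O)OC | intermediate
20 | methyl (12Z)-8-oxo-6α-(4,4,5,5-tetramethyl-1,3,2-dioxaborolan-2-yl)-17-norlabda-12,14-dien-19-oate | C=C/C(C)=C\C[C@H]1C(=O)C[C@H](B3OC(C)(C)C(C)(C)O3)[C@@H]2[C@]1(C)CCC[C@]2(C)C(=O)OC | intermediate
21 | methyl (12Z)-6α-hydroxy-8-oxo-17-norlabda-12,14-dien-19-oate | C=C/C(C)=C\C[C@H]1C(=O)C[C@H](O)[C@@H]2[C@]1(C)CCC[C@]2(C)C(=O)OC | intermediate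
22 | methyl (12Z)-6α-hydroxylabda-8(17),12,14-trien-19-oate | C=C/C(C)=C\C[C@H]1C(=C)C[C@H](O)[C@@H]2[C@]1(C)CCC[C@]2(C)C(=O)OC | intermediate
23 | methyl (12Z)-6α-acetoxylabda-8(17),12,14-trien-19-oate | C=C/C(C)=C\C[C@H]1C(=C)C[C@H](OC(C)=O)[C@@H]2[C@]1(C)CCC[C@]2(C)C(=O)OC | target

Total step count: 15. Longest linear sequence: 13 steps (steps 1 to 9, then 12 to 15); the side-chain bromide is made in steps 10 and 11 and joined in step 12.

Steps most likely to fail

Step 7. The conjugate addition has to join the neopentyl C5 to a β,β-disubstituted enoate; it may be slow and reversible, so that the C7 enolate instead closes onto the C19 ester, or the facial control of C10 relative to C4 may be weak. The fallback makes the acceptor doubly activated and sets out from 6. Knoevenagel condensation of 6 with dimethyl malonate (TiCl4, pyridine, THF) should give the alkylidene malonate F1. Tsuji–Wacker oxidation as in step 6 then gives the keto triester F2. With KOt-Bu in THF at −20 → 23 °C the C5 enolate should add rapidly to the alkylidene malonate, and one of the malonate esters then serves as the acyl acceptor for C7, giving the 9-carbomethoxy dione F3. Krapcho dealkoxycarbonylation (LiCl, wet DMSO, 130 °C) removes the extra ester and comes back to the route at 10.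

Step 12. Proton exchange between product and enolate may lead to double alkylation, the Z-dienyl bromide may ionise and isomerise, and the C9 equilibration may stop short. The fallback alkylates one stage earlier and sets out from 10. The dianion of 10 (LiN(i-Pr)2, 2.2 equiv, THF/HMPA, −78 → 0 °C) should react with 17 at C9, the less hindered γ-position, to give the 9-alkyl dione F4, whose C9 centre equilibrates through the enol forms. Methanol and TsOH as in step 8 give the vinylogous ester F5, and Luche reduction followed by dilute HCl as in step 9 comes back to the route at 19.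

Step 13. The bulky copper boryl species may fail to reach the hindered C6, or may add to the side-chain diene. The fallback sets out from 19 and uses a smaller nucleophile. Nucleophilic epoxidation (t-BuOOH, DBU, CH2Cl2, 0 °C) from the open α face should give the 6α,7α-epoxy ketone F6. SmI2 (THF/MeOH, −78 °C) cleaves the C7–O bond next to the carbonyl and comes back to the route at 21.

Further compounds
F1 | step 7 | dimethyl 2-[(6S)-6-(methoxycarbonyl)-6-methylnon-8-en-2-ylidene]malonate | COC(=O)C(C(=O)OC)=C(C)CCC[C@@](C)(CC=C)C(=O)OC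
F2 | step 7 | dimethyl 2-[(6S)-6-(methoxycarbonyl)-6-methyl-8-oxononan-2-ylidene]malonate | COC(=O)C(C(=O)OC)=C(C)CCC[C@@](C)(CC(C)=O)C(=O)OC
F3 | step 7 | methyl 9-(methoxycarbonyl)-6,8-dioxo-11,12,13,14,15,16,17-heptanorlabdan-19-oate (C9 epimers, enolised) | COC(=O)C1C(=O)CC(=O)[C@@H]2[C@]1(C)CCC[C@]2(C)C(=O)OC
F4 | step 12 | methyl (12Z)-6,8-dioxo-17-norlabda-12,14-dien-19-oate | C=C/C(C)=C\C[C@H]1C(=O)CC(=O)[C@@H]2[C@]1(C)CCC[C@]2(C)C(=O)OC
F5 | step 12 | methyl (12Z)-8-methoxy-6-oxo-17-norlabda-7,12,14-trien-19-oate | C=C/C(C)=C\C[C@H]1C(OC)=CC(=O)[C@@H]2[C@]1(C)CCC[C@]2(C)C(=O)OC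
F6 | step 13 | methyl (12Z)-6α,7α-epoxy-8-oxo-17-norlabda-12,14-dien-19-oate | C=C/C(C)=C\C[C@H]1C(=O)[C@@H]3O[C@@H]3[C@@H]2[C@]1(C)CCC[C@]2(C)C(=O)OC
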